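(The numbers of this flask were set for the occasion; the run is a simulation.)

Slowness in this flask begins at the solid, which has to dissolve before it can react.

    starting material ⇌ intermediate A (K1 = 0.449, k1 = 2.59 × 10⁻⁴ s⁻¹)
    intermediate A ⇌ intermediate B (K2 = 6.9, k2 = 1.97 × 10⁻⁴ s⁻¹)
    starting material → target (k3 = 0.00108 s⁻¹)
    intermediate B → intermediate C (k4 = 1.42 × 10⁻⁴ s⁻¹)
    intermediate C ⇌ intermediate D (K5 = 0.143, k5 = 6.14 × 10⁻⁵ s⁻¹)
    starting material + target → side product (k6 = 7.67 × 10⁻⁴ L mol⁻¹ s⁻¹)
    solid substrate ⇌ starting material, rate k7*(cs7 - [starting material]) while solid is left; crystals form when [starting material] > cs7 (cs7 = 0.12 M, k7 = 5.24 × 10⁻⁴ s⁻¹)

solid substrate 0.38 M; time 3.0 d

- a species is counted by the solid substrate in it: one side product counts as two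
- given per volume of solution although it is solid: solid substrate
- at the start none of the solid substrate is in solution
- what has only dissolved of solid substrate counts as not reacted
- the reaction counts as stopped when no species that holds the solid substrate changes by six tenths of a point or more over the second half of the time
- run time (flask): 3.0 d

1. which holds at 3.0 d: what has brought the reaction to rest, or that it has not come to rest (for what has run out or reacted, a solid counts together with what of it has only dissolved) (it is still moving / forward and back rates have come level / all of the solid substrate has reacted)
2. how much target there is at 3.0 d, in percent of the solid substrate charged

Count half-lives. Dissolved starting material goes directly to target with a half-life of 0.178 h, shorter than the 0.367 h of dissolving, so while solid is left I expect starting material to stay below its solubility of 0.12 M, used about as fast as it arrives. At full dissolving speed your charge needs 1.68 h, far less than the 3.0 d allowed, so I expect the reaction to end by consuming the charge. The neighbouring flask with 0.65 M looks the same: same constants, same solubility, and 2.87 h of feeding at that speed, also well inside the time.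

The two flasks should part elsewhere. Starting material leaves either alone, to target, or together with a target, to side product. Carry the break-even target level, 1.41 M: the target concentration at which both ways use starting material equally fast, the direct constant over the coupling constant. Target climbs from nothing, so I take half the charge as its mean, which gives a ratio to break-even of 0.135. Each coupling also destroys a target, so the target yield is one minus the ratio over one plus the ratio: 76.2%, setting aside the path through intermediate A. The neighbouring flask holds the same level against a larger charge, so it should lose a larger share.

The forecast says all of the solid substrate has reacted and 76.9%, holding that “direct route to target far outruns the net leak”; its yield stands above mine.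

The simulation gives all of the solid substrate has reacted and 76.9%, so the forecast is right on both, with 0% solid left. Target already read 76.8% at 0.300 d, so this flask's 3.0 d is mostly standing time.

Half of this flask's final 0.292 M of target against break-even gives a ratio of 0.104, so the coupling ran well behind the direct step. With two counted per coupling, that means 18.8% of the charge as side product, beside the 18.6% in the flask. In the neighbouring flask, the same target share puts the ratio at 0.177, which gives 30.1% side product and 69.9% target. Computed, it ends with 27.4% side product and 68.2% target.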